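**Retrosynthetic overview**

1. Target ⇒ cut the bond between the quaternary carbon and the E-olefin: a copper-catalysed enantioselective SN2' union (a 1'–3 coupling, as in botryococcene assembly) of a ring-bearing (E)-allylic phosphate with the (E)-alkenylalane of a C17 side-chain alkyne.
2. Ring fragment ⇒ (2E,6Z)-farnesyl acetate: the only ring is closed by a formaldehyde-initiated cationic cyclisation that imitates the C-methylation–cyclisation of the biosynthesis and sets both ring stereocentres at once; CH2OH is then reduced to CH3.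
3. (2E,6Z)-Farnesyl acetate ⇒ nerylacetone (methyl ketone → alkyne → carboalumination).
4. Side-chain alkyne ⇒ isopropyl-B(pin) by reagent-controlled boronic ester homologation (four CH(CH3) and four CH2 insertions), then deborylative alkynylation.
5. Order: the ring is formed first (step 3); the two fragments are joined last (step 13).

Assumption: nerylacetone (≥95% Z), isopropyl-B(pin), ethyl 2,4,6-triisopropylbenzoate and both sparteine enantiomers are bought; the enantiomer of each chiral catalyst (acid in step 3, NHC ligand in step 13) is picked by a short screen to give the configurations drawn.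

Locants used in the comments: ring C1–C6 as in the name of 23 (C2 carries the chain, C6 the methyl); side chain C1'–C15' counted from the ring (C3' quaternary; C6', C9', C10', C13' methyl-bearing).

**Route**

Step 1
Reactants: 1 nerylacetone [(5Z)-6,10-dimethylundeca-5,9-dien-2-one]
Product: 3 (5Z)-6,10-dimethylundeca-5,9-dien-1-yne, via enol phosphate 2 (not isolated)
Conditions: LiN(i-Pr)2 (1.05 equiv), THF, −78 °C; ClP(O)(OEt)2; then LiN(i-Pr)2 (2.3 equiv), −78 °C → rt
Reagents that add atoms: none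
Why: Kinetic enolisation on the methyl side and O-phosphorylation give the terminal enol phosphate, whose base-induced β-elimination (Negishi methyl ketone to alkyne conversion) gives the terminal alkyne without touching the Z olefin.

Step 2
Reactants: 3 (5Z)-6,10-dimethylundeca-5,9-dien-1-yne
Product: 6 (2E,6Z)-3,7,11-trimethyldodeca-2,6,10-trien-1-yl acetate, via alkenylalane 4 (not isolated), via lithium alkoxide 5 (not isolated)
Conditions: Me3Al (2 equiv), Cp2ZrCl2 (25 mol %), (CH2Cl)2, rt; volatiles off; n-BuLi, THF, −78 → 0 °C; (CH2O)n; then Ac2O, DMAP, 0 °C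
Reagents that add atoms: trimethylaluminium C[Al](C)C; formaldehyde (as paraformaldehyde) C=O; acetic anhydride CC(=O)OC(C)=O
Why: Zirconium-catalysed syn carboalumination (Negishi) puts Me and Al cis across the alkyne (E olefin, >98%), the alanate is hydroxymethylated with retention by formaldehyde, and the alkoxide is acetylated in the same flask.

Step 3
Reactants: 6 (2E,6Z)-3,7,11-trimethyldodeca-2,6,10-trien-1-yl acetate
Product: 7 (2E)-5-[(1S,3S)-3-(hydroxymethyl)-2,2-dimethyl-6-methylidenecyclohexyl]-3-methylpent-2-en-1-yl acetate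
Conditions: (CH2O)n (1.1 equiv), BINOL-derived N-triflyl imidodiphosphorimidate Brønsted acid (IDPi, 5 mol %), CHCl3/(CF3)3COH, −40 °C; aq. NaHCO3/MeOH work-up
Reagents that add atoms: formaldehyde (as paraformaldehyde) C=O
Why: Proposed new method: a confined chiral Brønsted acid protonates formaldehyde to a hydroxycarbenium ion that plays the part of the biological methyl cation, adding to C10 of the terminal olefin of 6 while C11 is captured by the 6Z olefin through a chair transition state (anti addition puts CH2OH equatorial, the Z geometry forces the side chain axial, so the two ring stereocentres come out trans, and the catalyst pocket picks the olefin face and hence the 1S,3S series), and the cascade ends by loss of a methyl proton because the ring C1–H is equatorial (not aligned with the cationic p orbital) and the aligned axial C5–H is shielded by the axial side chain; the closest known reactions are the IDPi-catalysed asymmetric intermolecular Prins reaction of olefins with paraformaldehyde and IDPi-catalysed polyene cyclisations (Prins-initiated cation–olefin cyclisation).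

Step 4
Reactants: 7 (2E)-5-[(1S,3S)-3-(hydroxymethyl)-2,2-dimethyl-6-methylidenecyclohexyl]-3-methylpent-2-en-1-yl acetate
Product: 9 (2E)-3-methyl-5-[(1S,3S)-2,2,3-trimethyl-6-methylidenecyclohexyl]pent-2-en-1-ol, via mesylate 8 (not isolated)
Conditions: MsCl, Et3N, THF, 0 °C; filter; LiBHEt3 (5 equiv), THF, 0 °C → rt
Reagents that add atoms: none
Why: Sulfonylation followed by SN2 displacement with the strongly nucleophilic triethylborohydride turns CH2OH into CH3 without touching a stereocentre, and the same hydride cleaves the acetate to the allylic alcohol (reductive deoxygenation plus ester reduction).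

Step 5
Reactants: 9 (2E)-3-methyl-5-[(1S,3S)-2,2,3-trimethyl-6-methylidenecyclohexyl]pent-2-en-1-ol
Product: 10 diethyl (2E)-3-methyl-5-[(1S,3S)-2,2,3-trimethyl-6-methylidenecyclohexyl]pent-2-en-1-yl phosphate
Conditions: ClP(O)(OEt)2, pyridine, DMAP (cat.), CH2Cl2, 0 °C → rt
Reagents that add atoms: diethyl chlorophosphate CCOP(=O)(Cl)OCC
Why: O-phosphorylation of the primary allylic alcohol installs the leaving group for the allylic substitution; no stereocentre is involved.

Step 6
Reactants: 11 2-isopropyl-4,4,5,5-tetramethyl-1,3,2-dioxaborolane [isopropyl-B(pin)]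
Product: 12 4,4,5,5-tetramethyl-2-[(2S)-3-methylbutan-2-yl]-1,3,2-dioxaborolane
Conditions: ethyl 2,4,6-triisopropylbenzoate, s-BuLi, (+)-sparteine, Et2O, −78 °C, 5 h; then 11, −78 °C → 35 °C
Reagents that add atoms: ethyl 2,4,6-triisopropylbenzoate CCOC(=O)c1c(C(C)C)cc(C(C)C)cc1C(C)C
Why: Lithiation–borylation (Hoppe–Aggarwal homologation): (+)-sparteine-directed deprotonation gives the (R)-lithiated benzoate, which is borylated with retention and rearranges by 1,2-metallate shift with inversion, setting C13' under reagent control.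

Step 7
Reactants: 12 4,4,5,5-tetramethyl-2-[(2S)-3-methylbutan-2-yl]-1,3,2-dioxaborolane
Product: 14 2-[(3R)-3,4-dimethylpentyl]-4,4,5,5-tetramethyl-1,3,2-dioxaborolane, via boronic ester 13 (not isolated)
Conditions: BrCH2Cl, n-BuLi, Et2O, −78 °C → rt; then again BrCH2Cl, n-BuLi, −78 °C → rt
Reagents that add atoms: bromochloromethane ClCBr
Why: Two Matteson homologations with LiCH2Cl insert CH2 twice by 1,2-metallate rearrangement with retention at the migrating carbon.

Step 8
Reactants: 14 2-[(3R)-3,4-dimethylpentyl]-4,4,5,5-tetramethyl-1,3,2-dioxaborolane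
Product: 15 4,4,5,5-tetramethyl-2-[(2S,5R)-5,6-dimethylheptan-2-yl]-1,3,2-dioxaborolane
Conditions: ethyl 2,4,6-triisopropylbenzoate, s-BuLi, (+)-sparteine, Et2O, −78 °C, 5 h; then 14, −78 °C → 35 °C
Reagents that add atoms: ethyl 2,4,6-triisopropylbenzoate CCOC(=O)c1c(C(C)C)cc(C(C)C)cc1C(C)C
Why: Lithiation–borylation with the (R)-lithiated benzoate (retentive borylation, invertive 1,2-metallate shift) sets C10' under reagent control.

Step 9
Reactants: 15 4,4,5,5-tetramethyl-2-[(2S,5R)-5,6-dimethylheptan-2-yl]-1,3,2-dioxaborolane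
Product: 16 4,4,5,5-tetramethyl-2-[(2S,3S,6R)-3,6,7-trimethyloctan-2-yl]-1,3,2-dioxaborolane
Conditions: ethyl 2,4,6-triisopropylbenzoate, s-BuLi, (+)-sparteine, Et2O, −78 °C, 5 h; then 15, −78 °C → 35 °C, 16 h
Reagents that add atoms: ethyl 2,4,6-triisopropylbenzoate CCOC(=O)c1c(C(C)C)cc(C(C)C)cc1C(C)C
Why: A second lithiation–borylation with the same (R)-carbenoid sets C9' and gives the anti (erythro) vicinal dimethyl pair, the reagent overriding any bias from the neighbouring centre.

Step 10
Reactants: 16 4,4,5,5-tetramethyl-2-[(2S,3S,6R)-3,6,7-trimethyloctan-2-yl]-1,3,2-dioxaborolane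
Product: 18 4,4,5,5-tetramethyl-2-[(3R,4S,7R)-3,4,7,8-tetramethylnonyl]-1,3,2-dioxaborolane, via boronic ester 17 (not isolated)
Conditions: BrCH2Cl, n-BuLi, Et2O, −78 °C → rt; then again BrCH2Cl, n-BuLi, −78 °C → rt
Reagents that add atoms: bromochloromethane ClCBr
Why: Two Matteson homologations insert the two CH2 groups with retention at the migrating carbon.

Step 11
Reactants: 18 4,4,5,5-tetramethyl-2-[(3R,4S,7R)-3,4,7,8-tetramethylnonyl]-1,3,2-dioxaborolane
Product: 19 4,4,5,5-tetramethyl-2-[(2R,5R,6S,9R)-5,6,9,10-tetramethylundecan-2-yl]-1,3,2-dioxaborolane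
Conditions: ethyl 2,4,6-triisopropylbenzoate, s-BuLi, (−)-sparteine, Et2O, −78 °C, 5 h; then 18, −78 °C → 35 °C
Reagents that add atoms: ethyl 2,4,6-triisopropylbenzoate CCOC(=O)c1c(C(C)C)cc(C(C)C)cc1C(C)C
Why: Lithiation–borylation with the (S)-lithiated benzoate from (−)-sparteine (retentive borylation, invertive 1,2-metallate shift) sets C6'.

Step 12
Reactants: 19 4,4,5,5-tetramethyl-2-[(2R,5R,6S,9R)-5,6,9,10-tetramethylundecan-2-yl]-1,3,2-dioxaborolane
Product: 21 (3R,6R,7S,10R)-3,6,7,10,11-pentamethyldodec-1-yne, via vinyl carbamate 20 (not isolated)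
Conditions: vinyl N,N-diisopropylcarbamate, s-BuLi, TMEDA, THF, −78 °C; then 19; I2, MeOH, −78 °C → rt; NaOMe; concentrate; LiN(i-Pr)2 (3 equiv), THF, −78 °C → rt
Reagents that add atoms: vinyl N,N-diisopropylcarbamate C=COC(=O)N(C(C)C)C(C)C
Why: Zweifel-type coupling of the boronic ester with the α-lithiated vinyl carbamate (1,2-migration with retention, then boron–iodine elimination) gives the alkenyl carbamate, and base-induced 1,2-elimination of carbamate gives the terminal alkyne with C6' unchanged (deborylative alkynylation).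

Step 13
Reactants: 21 (3R,6R,7S,10R)-3,6,7,10,11-pentamethyldodec-1-yne; 10 diethyl (2E)-3-methyl-5-[(1S,3S)-2,2,3-trimethyl-6-methylidenecyclohexyl]pent-2-en-1-yl phosphate
Product: 23 (2S,6S)-2-[(3S,4E,6R,9R,10S,13R)-3-ethenyl-3,6,9,10,13,14-hexamethylpentadec-4-en-1-yl]-1,1,6-trimethyl-3-methylidenecyclohexane, via alkenylalane 22 (not isolated)
Conditions: 21, i-Bu2AlH (1.0 equiv), hexanes, 55 °C, 5 h; then 10, CuCl2·2H2O (5 mol %), chiral sulfonate-bearing imidazolinium salt (NHC precursor, 6 mol %), THF, −15 °C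
Reagents that add atoms: none
Why: Syn hydroalumination gives the (E)-alkenylalane, and copper-catalysed enantioselective allylic substitution (SN2') delivers it with retention of olefin geometry to the γ-carbon of the trisubstituted allylic phosphate, creating the quaternary C3' centre (S, catalyst-controlled), the vinyl group and the E olefin in one step.

**Compound list**

1 | nerylacetone, (5Z)-6,10-dimethylundeca-5,9-dien-2-one | CC(=O)CC/C=C(/C)CCC=C(C)C | starting material
2 | diethyl (5Z)-6,10-dimethylundeca-1,5,9-trien-2-yl phosphate | C=C(OP(=O)(OCC)OCC)CC/C=C(/C)CCC=C(C)C | intermediate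
3 | (5Z)-6,10-dimethylundeca-5,9-dien-1-yne | C#CCC/C=C(/C)CCC=C(C)C | intermediate
4 | dimethyl[(1E,5Z)-2,6,10-trimethylundeca-1,5,9-trien-1-yl]alumane | C[Al](C)/C=C(\C)CC/C=C(/C)CCC=C(C)C | intermediate
5 | lithium (2E,6Z)-3,7,11-trimethyldodeca-2,6,10-trien-1-olate (aluminate, drawn as the lithium alkoxide) | [Li+].[O-]C/C=C(\C)CC/C=C(/C)CCC=C(C)C | intermediate
6 | (2E,6Z)-3,7,11-trimethyldodeca-2,6,10-trien-1-yl acetate | CC(=O)OC/C=C(\C)CC/C=C(/C)CCC=C(C)C | intermediate
7 | (2E)-5-[(1S,3S)-3-(hydroxymethyl)-2,2-dimethyl-6-methylidenecyclohexyl]-3-methylpent-2-en-1-yl acetate | CC(=O)OC/C=C(\C)CC[C@H]1C(=C)CC[C@H](CO)C1(C)C | intermediate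
8 | (2E)-5-[(1S,3S)-3-{[(methanesulfonyl)oxy]methyl}-2,2-dimethyl-6-methylidenecyclohexyl]-3-methylpent-2-en-1-yl acetate | CC(=O)OC/C=C(\C)CC[C@H]1C(=C)CC[C@H](COS(C)(=O)=O)C1(C)C | intermediate
9 | (2E)-3-methyl-5-[(1S,3S)-2,2,3-trimethyl-6-methylidenecyclohexyl]pent-2-en-1-ol | OC/C=C(\C)CC[C@H]1C(=C)CC[C@H](C)C1(C)C | intermediate
10 | diethyl (2E)-3-methyl-5-[(1S,3S)-2,2,3-trimethyl-6-methylidenecyclohexyl]pent-2-en-1-yl phosphate | CCOP(=O)(OCC)OC/C=C(\C)CC[C@H]1C(=C)CC[C@H](C)C1(C)C | intermediate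
11 | 2-isopropyl-4,4,5,5-tetramethyl-1,3,2-dioxaborolane | CC(C)B1OC(C)(C)C(C)(C)O1 | starting material
12 | 4,4,5,5-tetramethyl-2-[(2S)-3-methylbutan-2-yl]-1,3,2-dioxaborolane | CC(C)[C@H](C)B1OC(C)(C)C(C)(C)O1 | intermediate
13 | 2-[(2R)-2,3-dimethylbutyl]-4,4,5,5-tetramethyl-1,3,2-dioxaborolane | CC(C)[C@H](C)CB1OC(C)(C)C(C)(C)O1 | intermediate
14 | 2-[(3R)-3,4-dimethylpentyl]-4,4,5,5-tetramethyl-1,3,2-dioxaborolane | CC(C)[C@H](C)CCB1OC(C)(C)C(C)(C)O1 | intermediate
15 | 4,4,5,5-tetramethyl-2-[(2S,5R)-5,6-dimethylheptan-2-yl]-1,3,2-dioxaborolane | CC(C)[C@H](C)CC[C@H](C)B1OC(C)(C)C(C)(C)O1 | intermediate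
16 | 4,4,5,5-tetramethyl-2-[(2S,3S,6R)-3,6,7-trimethyloctan-2-yl]-1,3,2-dioxaborolane | CC(C)[C@H](C)CC[C@H](C)[C@H](C)B1OC(C)(C)C(C)(C)O1 | intermediate
17 | 4,4,5,5-tetramethyl-2-[(2R,3S,6R)-2,3,6,7-tetramethyloctyl]-1,3,2-dioxaborolane | CC(C)[C@H](C)CC[C@H](C)[C@H](C)CB1OC(C)(C)C(C)(C)O1 | intermediate
18 | 4,4,5,5-tetramethyl-2-[(3R,4S,7R)-3,4,7,8-tetramethylnonyl]-1,3,2-dioxaborolane | CC(C)[C@H](C)CC[C@H](C)[C@H](C)CCB1OC(C)(C)C(C)(C)O1 | intermediate
19 | 4,4,5,5-tetramethyl-2-[(2R,5R,6S,9R)-5,6,9,10-tetramethylundecan-2-yl]-1,3,2-dioxaborolane | CC(C)[C@H](C)CC[C@H](C)[C@H](C)CC[C@@H](C)B1OC(C)(C)C(C)(C)O1 | intermediate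
20 | (3R,6R,7S,10R)-3,6,7,10,11-pentamethyldodec-1-en-2-yl N,N-diisopropylcarbamate | CC(C)[C@H](C)CC[C@H](C)[C@H](C)CC[C@@H](C)C(=C)OC(=O)N(C(C)C)C(C)C | intermediate
21 | (3R,6R,7S,10R)-3,6,7,10,11-pentamethyldodec-1-yne | CC(C)[C@H](C)CC[C@H](C)[C@H](C)CC[C@@H](C)C#C | intermediate
22 | bis(2-methylpropyl)[(1E,3R,6R,7S,10R)-3,6,7,10,11-pentamethyldodec-1-en-1-yl]alumane | CC(C)[C@H](C)CC[C@H](C)[C@H](C)CC[C@@H](C)/C=C/[Al](CC(C)C)CC(C)C | intermediate
23 | (2S,6S)-2-[(3S,4E,6R,9R,10S,13R)-3-ethenyl-3,6,9,10,13,14-hexamethylpentadec-4-en-1-yl]-1,1,6-trimethyl-3-methylidenecyclohexane | C=C[C@@](C)(/C=C/[C@H](C)CC[C@@H](C)[C@@H](C)CC[C@@H](C)C(C)C)CC[C@H]1C(=C)CC[C@H](C)C1(C)C | target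

**Step count and risks**

Total: 13 steps. Longest linear sequence: 8 steps (steps 6–13, from isopropyl-B(pin)); the ring branch is 5 steps plus the union.

Most likely to fail:

Step 3 (hydroxymethylative cyclisation). This is an unprecedented reaction: the formaldehyde ene reaction at the terminal olefin, attack at the inner olefin, endocyclic proton loss or low ee could each win. Fallback, setting out from 6 and coming back at 9: the methyl group and the ring are installed in separate events. Allylic oxidation of the terminal E methyl group of 6 (SeO2 cat., t-BuOOH, CH2Cl2) gives (2E,6Z,10E)-12-hydroxy-3,7,11-trimethyldodeca-2,6,10-trien-1-yl acetate F1. Phosphorylation (ClP(O)(OEt)2, pyridine) gives (2E,6Z,10E)-12-[(diethoxyphosphoryl)oxy]-3,7,11-trimethyldodeca-2,6,10-trien-1-yl acetate F2. Copper-catalysed enantioselective SN2' methylation (Me2Zn, CuCl2·2H2O, chiral NHC ligand, THF, −15 °C) gives (2E,6Z,10S)-3,7,10,11-tetramethyldodeca-2,6,11-trien-1-yl acetate F3, which carries the methyl stereocentre next to an isopropenyl group. Protonation of that 1,1-disubstituted olefin (HNTf2 cat., (CF3)2CHOH/CH2Cl2, −40 °C) starts the same chair cyclisation, now controlled by the equatorial methyl group, and gives (2E)-3-methyl-5-[(1S,3S)-2,2,3-trimethyl-6-methylidenecyclohexyl]pent-2-en-1-yl acetate F4. K2CO3 in MeOH then gives 9.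

Step 13 (fragment union). The α-branched alkenylalane and the remote-branched phosphate may give low SN2' selectivity or low er. Fallback, setting out from 21 and 10 and coming back at 23: deprotonative alumination of 21 (i-Bu2AlH, Et3N 5 mol %, hexanes) gives bis(2-methylpropyl)[(3R,6R,7S,10R)-3,6,7,10,11-pentamethyldodec-1-yn-1-yl]alumane F5. The same copper–NHC allylic substitution with 10 then transfers the small, linear alkynyl group and gives (2S,6S)-2-[(3S,6R,9R,10S,13R)-3-ethenyl-3,6,9,10,13,14-hexamethylpentadec-4-yn-1-yl]-1,1,6-trimethyl-3-methylidenecyclohexane F6. Dissolving-metal reduction (Na, NH3/THF, −78 → −33 °C) converts the alkyne into the E olefin and leaves the isolated vinyl and methylidene groups alone, giving 23.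

Step 9 (second consecutive CH(CH3) insertion). The α-branched secondary boronic ester 15 may borylate slowly with the sparteine-bound carbenoid, and each such insertion runs at only about 97:3 selectivity. Fallback, setting out from 15 and coming back at 17 (isolated here): Zweifel olefination of 15 with 2-propenyllithium (from 2-bromopropene and t-BuLi; then I2, MeOH, NaOMe) gives (3S,6R)-2,3,6,7-tetramethyloct-1-ene F7. Catalyst-controlled anti-Markovnikov hydroboration (pinacolborane, CoCl2, chiral iminopyridine–oxazoline ligand, NaBHEt3) sets C9' and gives 17. One Matteson homologation (BrCH2Cl, n-BuLi) then gives 18.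

**Further compounds**

F1 | step 3 | (2E,6Z,10E)-12-hydroxy-3,7,11-trimethyldodeca-2,6,10-trien-1-yl acetate | CC(=O)OC/C=C(\C)CC/C=C(/C)CC/C=C(\C)CO
F2 | step 3 | (2E,6Z,10E)-12-[(diethoxyphosphoryl)oxy]-3,7,11-trimethyldodeca-2,6,10-trien-1-yl acetate | CC(=O)OC/C=C(\C)CC/C=C(/C)CC/C=C(\C)COP(=O)(OCC)OCC
F3 | step 3 | (2E,6Z,10S)-3,7,10,11-tetramethyldodeca-2,6,11-trien-1-yl acetate | CC(=O)OC/C=C(\C)CC/C=C(/C)CC[C@H](C)C(C)=C
F4 | step 3 | (2E)-3-methyl-5-[(1S,3S)-2,2,3-trimethyl-6-methylidenecyclohexyl]pent-2-en-1-yl acetate | CC(=O)OC/C=C(\C)CC[C@H]1C(=C)CC[C@H](C)C1(C)C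
F5 | step 13 | bis(2-methylpropyl)[(3R,6R,7S,10R)-3,6,7,10,11-pentamethyldodec-1-yn-1-yl]alumane | CC(C)[C@H](C)CC[C@H](C)[C@H](C)CC[C@@H](C)C#C[Al](CC(C)C)CC(C)C
F6 | step 13 | (2S,6S)-2-[(3S,6R,9R,10S,13R)-3-ethenyl-3,6,9,10,13,14-hexamethylpentadec-4-yn-1-yl]-1,1,6-trimethyl-3-methylidenecyclohexane | C=C[C@@](C)(C#C[C@H](C)CC[C@@H](C)[C@@H](C)CC[C@@H](C)C(C)C)CC[C@H]1C(=C)CC[C@H](C)C1(C)C
F7 | step 9 | (3S,6R)-2,3,6,7-tetramethyloct-1-ene | CC(C)[C@H](C)CC[C@H](C)C(C)=C
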